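The plan rests on cutting the C3–C4 bond of ring A (drimane numbering). Ring B (C5–C10, with the C8 methyl) is the ring of (S)-carvone and the isopropenyl carbon on C5 is C4, so the feature exploited is the C4 gem-dimethyl carbon next to the C3 carbinol. Hydrogen-atom transfer to the isopropenyl CH2 writes the second C4 methyl and leaves a tertiary C4 radical. Its 6-exo addition to a pendant aldehyde closes ring A as a trans-decalin and sets C3 in one operation. The precursor is carvone bearing at its C6 (future C10) a methyl group and, trans to the isopropenyl group, a 3-oxopropyl chain.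

Key step: step 4

Remark on the chemistry: drimane numbering is used for all bicyclic compounds (ring A = C1–C5 and C10, ring B = C5–C10, C11 = the CH2 on C9). The target SMILES reads as (3R,5S,8S,9R,10R), an ent-drimane. It is a trans-decalin with the C10 and C8 methyls axial on the same face. The C3 ester oxygen, the C8 hydroxyl and the C9 CH2OAr group are all equatorial.

Step 1
Reactants: 1 (S)-(+)-carvone
Product: 3 (5S)-2,6-dimethyl-5-(prop-1-en-2-yl)cyclohex-2-en-1-one (6-methylcarvone as its C6 epimer mixture), via carvone lithium dienolate 2 (not isolated)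
Conditions: LiN(iPr)2, THF, −78 °C; MeI, −78 → 0 °C
Reagents that add atoms: methyl iodide, CI; LiN(iPr)2, [Li]N(C(C)C)C(C)C (lithium, to intermediate 2 only)
Why: Kinetic deprotonation of the enone at its alpha-prime CH2 followed by SN2 enolate alkylation is routine for carvone, and the configuration of the new C6 centre does not matter because the next enolisation erases it.

Step 2
Reactants: 3 6-methylcarvone; 4 allyl bromide
Product: 6 (5R,6R)-2,6-dimethyl-5-(prop-1-en-2-yl)-6-(prop-2-en-1-yl)cyclohex-2-en-1-one (allyl trans to isopropenyl), via methylcarvone lithium dienolate 5 (not isolated)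
Conditions: LiN(iPr)2, THF, −78 → 0 °C; allyl bromide, −78 °C → rt
Reagents that add atoms: LiN(iPr)2, [Li]N(C(C)C)C(C)C (lithium, to intermediate 5 only)
Why: In this enolate allylation the reactive allylic halide attacks the tetrasubstituted alpha-prime enolate on the face anti to the neighbouring isopropenyl group, so quaternary C10 forms with the three-carbon chain trans and the methyl cis to the isopropenyl group, and an allyl halide is chosen because an enal or acrylate acceptor would invite 1,2-addition, polymerisation or a second Michael closure onto the enone.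

Step 3
Reactants: 6 6-allyl-6-methylcarvone
Product: 7 3-[(1R,6R)-1,3-dimethyl-2-oxo-6-(prop-1-en-2-yl)cyclohex-3-en-1-yl]propanal (6-methyl-6-(3-oxopropyl)carvone)
Conditions: PdCl2(PhCN)2 (cat.), CuCl2·2H2O (cat.), AgNO2 (cat.), O2 (1 atm), tBuOH/MeNO2, rt
Reagents that add atoms: dioxygen, O=O
Why: The nitrite-modified, aldehyde-selective Wacker-type oxidation places oxygen on the terminal carbon of monosubstituted alkenes, a preference reinforced here by the quaternary carbon next to the allylic CH2, whereas the 1,1-disubstituted isopropenyl group and the trisubstituted enone are not oxidised by divalent palladium under these conditions.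

Step 4
Reactants: 7 6-methyl-6-(3-oxopropyl)carvone
Product: 8 (3R,5R,10R)-3-hydroxy-11-nordrim-7-en-9-one, which is (4aR,6R,8aR)-6-hydroxy-2,5,5,8a-tetramethyl-4a,5,6,7,8,8a-hexahydronaphthalen-1(4H)-one
Conditions: Fe(acac)3 (0.3 equiv), PhSiH3 (2.5 equiv), degassed EtOH (0.03 M), Ar, 60 °C
Reagents that add atoms: none
Why: An iron hydride generated from Fe(acac)3 and PhSiH3 transfers a hydrogen atom to the CH2 terminus of the isopropenyl group (Markovnikov sense), which creates the second C4 methyl and a nucleophilic tertiary radical at C4; this radical adds to the aldehyde carbon C3, and the resulting alkoxy radical is reduced by divalent iron and protonated by ethanol before it can fragment back. The closest known reaction type is the iron-catalysed hydrogen-atom-transfer reductive cyclisation of alkene-tethered carbonyl compounds, together with the intermolecular iron-hydride coupling of unactivated alkenes with aldehydes. Ring A closes in the 6-exo-trig mode through a chair in which the C5–C4 and C10–C1 bonds are both equatorial on ring B, an arrangement fixed by the trans relation set in step 2, so the fusion must be trans with the C10 methyl axial. The only new stereocentre, C3, is controlled by that chair: the carbonyl oxygen sits equatorial to avoid the axial hydrogens on C1 and C5, and because the addition is reversible the more stable equatorial alkoxy radical should be the one drained off, giving 3R. The step needs hydrogen-atom transfer to the electron-rich 1,1-disubstituted alkene rather than to the trisubstituted electron-poor enone, which the faster hydride transfer to unhindered terminal alkenes should secure, and the C4 radical cannot reach C7 of the enone without forming a four-membered ring. Oxygen is excluded and the solution kept dilute so that neither oxygenation of the radical nor intermolecular conjugate addition competes.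

Step 5
Reactants: 8 hydroxy enone
Product: 9 (3R,5R,10R)-3-(tert-butyldimethylsilyloxy)-11-nordrim-7-en-9-one
Conditions: TBSOTf, 2,6-lutidine, CH2Cl2, 0 °C
Reagents that add atoms: tert-butyldimethylsilyl triflate, CC(C)(C)[Si](C)(C)OS(=O)(=O)C(F)(F)F
Why: Silyl ether formation with the reactive triflate copes with a hydroxyl flanked by the C4 gem-dimethyl group and masks C3–OH so that C11–OH is later the only alcohol open to substitution, with no stereocentre touched.

Step 6
Reactants: 9 silyloxy enone
Product: 10 (3R,5S,10R)-3-(tert-butyldimethylsilyloxy)drima-7,9(11)-diene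
Conditions: Ph3PCH3Br, KOtBu, toluene, 90 °C
Reagents that add atoms: methyltriphenylphosphonium bromide, C[P+](c1ccccc1)(c1ccccc1)c1ccccc1.[Br-]
Why: Wittig methylenation under the KOtBu conditions used for hindered ketones brings in C11 while C8 is still sp2, so the carbonyl is flanked by only one quaternary carbon and carries no alpha hydrogen whose removal could epimerise a centre.

Step 7
Reactants: 10 diene
Product: 12 (3R,5S,9R,10R)-3-(tert-butyldimethylsilyloxy)drim-7-en-11-ol, via B-alkyl-9-BBN adduct 11 (not isolated)
Conditions: 9-BBN, THF, 0 → 50 °C; then NaOH, H2O2, 0 °C → rt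
Reagents that add atoms: 9-BBN, B1C2CCCC1CCC2 (boron unit, to intermediate 11 only); hydrogen peroxide, OO
Why: In this hydroboration–oxidation 9-BBN puts boron on the terminal C11 of the 1,1-disubstituted end of the diene in preference to the hindered trisubstituted C7=C8 bond and delivers hydrogen to C9 from the face opposite the axial C10 methyl, which sets 9R with an equatorial CH2OH after oxidation of the C–B bond with retention.

Step 8
Reactants: 12 homoallylic alcohol
Product: 14 (3R,5S,8S,9R,10R)-3-(tert-butyldimethylsilyloxy)drimane-8,11-diol, via C8 hydroperoxide 13 (not isolated)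
Conditions: Mn(dpm)3 (cat.), PhSiH3, O2 (1 atm), iPrOH/CH2Cl2, 0 °C → rt; then PPh3
Reagents that add atoms: dioxygen, O=O
Why: In this Mukaiyama hydration Markovnikov hydrogen-atom transfer to C7 gives the tertiary C8 radical, which O2 should capture on the face away from the axial C10 methyl because the other face suffers a 1,3-diaxial clash, so oxygen ends equatorial and the methyl axial (8S), and PPh3 reduces the hydroperoxide to the alcohol.

Step 9
Reactants: 14 diol; 15 umbelliferone (7-hydroxycoumarin)
Product: 16 7-{[(3R,5S,8S,9R,10R)-3-(tert-butyldimethylsilyloxy)-8-hydroxydriman-11-yl]oxy}-2H-chromen-2-one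
Conditions: PPh3, DIAD, THF, 0 → 40 °C
Reagents that add atoms: none
Why: In this Mitsunobu etherification only the primary C11 hydroxyl can be activated and displaced, since the tertiary C8 alcohol is inert and C3 is silylated, umbelliferone is acidic enough to protonate the betaine, and no stereocentre is involved because substitution occurs at a CH2 group.

Step 10
Reactants: 16 silyl ether
Product: 17 7-{[(3R,5S,8S,9R,10R)-3,8-dihydroxydriman-11-yl]oxy}-2H-chromen-2-one
Conditions: HF·pyridine, THF, 0 °C → rt
Reagents that add atoms: none
Why: Fluoride-driven silyl ether cleavage in a mildly acidic medium should spare the base-sensitive coumarin lactone, the aryl ether and the tertiary alcohol.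

Step 11
Reactants: 17 diol; 18 angelic acid
Product: 20 (3R,5S,8S,9R,10R)-8-hydroxy-11-[(2-oxo-2H-chromen-7-yl)oxy]driman-3-yl (Z)-2-methylbut-2-enoate (CNP0189964.2), via angelic 2,4,6-trichlorobenzoic anhydride 19 (not isolated)
Conditions: 18, 2,4,6-trichlorobenzoyl chloride, Et3N, toluene, rt; then 17, 80 °C
Reagents that add atoms: 2,4,6-trichlorobenzoyl chloride, O=C(Cl)c1c(Cl)cc(Cl)cc1Cl (to intermediate 19 only)
Why: Yamaguchi-type mixed-anhydride esterification run without a nucleophilic catalyst is the established way to angeloylate hindered secondary alcohols without Z to E drift to the tiglate, the alcohol attacks the less hindered angeloyl carbonyl, the tertiary C8 hydroxyl stays free, and C3 keeps its configuration because its C–O bond is not broken.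

Compound list
1 | (S)-(+)-carvone | O=C1C[C@H](CC=C1C)C(C)=C | starting material
2 | lithium (3S)-6-methyl-3-(prop-1-en-2-yl)cyclohexa-1,5-dien-1-olate | [Li]OC1=C[C@H](CC=C1C)C(C)=C | intermediate
3 | (5S)-2,6-dimethyl-5-(prop-1-en-2-yl)cyclohex-2-en-1-one, C6 epimer mixture | CC1[C@H](CC=C(C)C1=O)C(C)=C | intermediate
4 | allyl bromide | C=CCBr | starting material
5 | lithium (3R)-2,6-dimethyl-3-(prop-1-en-2-yl)cyclohexa-1,5-dien-1-olate | [Li]OC1=C(C)[C@H](CC=C1C)C(C)=C | intermediate
6 | (5R,6R)-2,6-dimethyl-5-(prop-1-en-2-yl)-6-(prop-2-en-1-yl)cyclohex-2-en-1-one | C=CC[C@]1(C)[C@H](CC=C(C)C1=O)C(C)=C | intermediate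
7 | 3-[(1R,6R)-1,3-dimethyl-2-oxo-6-(prop-1-en-2-yl)cyclohex-3-en-1-yl]propanal | O=CCC[C@]1(C)[C@H](CC=C(C)C1=O)C(C)=C | intermediate
8 | (3R,5R,10R)-3-hydroxy-11-nordrim-7-en-9-one | O[C@@H]1CC[C@]2(C)[C@H](CC=C(C)C2=O)C1(C)C | intermediate
9 | (3R,5R,10R)-3-(tert-butyldimethylsilyloxy)-11-nordrim-7-en-9-one | CC(C)(C)[Si](C)(C)O[C@@H]1CC[C@]2(C)[C@H](CC=C(C)C2=O)C1(C)C | intermediate
10 | (3R,5S,10R)-3-(tert-butyldimethylsilyloxy)drima-7,9(11)-diene | CC(C)(C)[Si](C)(C)O[C@@H]1CC[C@]2(C)[C@H](CC=C(C)C2=C)C1(C)C | intermediate
11 | 9-BBN adduct of 10 with boron on C11, ring configuration as in 12 | CC(C)(C)[Si](C)(C)O[C@@H]1CC[C@]2(C)[C@H](CC=C(C)[C@H]2CB3C4CCCC3CCC4)C1(C)C | intermediate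
12 | (3R,5S,9R,10R)-3-(tert-butyldimethylsilyloxy)drim-7-en-11-ol | CC(C)(C)[Si](C)(C)O[C@@H]1CC[C@]2(C)[C@H](CC=C(C)[C@H]2CO)C1(C)C | intermediate
13 | (3R,5S,8S,9R,10R)-3-(tert-butyldimethylsilyloxy)-8-hydroperoxydriman-11-ol | CC(C)(C)[Si](C)(C)O[C@@H]1CC[C@]2(C)[C@H](CC[C@](C)(OO)[C@H]2CO)C1(C)C | intermediate
14 | (3R,5S,8S,9R,10R)-3-(tert-butyldimethylsilyloxy)drimane-8,11-diol | CC(C)(C)[Si](C)(C)O[C@@H]1CC[C@]2(C)[C@H](CC[C@](C)(O)[C@H]2CO)C1(C)C | intermediate
15 | umbelliferone | Oc1ccc2ccc(=O)oc2c1 | starting material
16 | 7-{[(3R,5S,8S,9R,10R)-3-(tert-butyldimethylsilyloxy)-8-hydroxydriman-11-yl]oxy}-2H-chromen-2-one | CC(C)(C)[Si](C)(C)O[C@@H]1CC[C@]2(C)[C@H](CC[C@](C)(O)[C@H]2COc2ccc3ccc(=O)oc3c2)C1(C)C | intermediate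
17 | 7-{[(3R,5S,8S,9R,10R)-3,8-dihydroxydriman-11-yl]oxy}-2H-chromen-2-one | O[C@@H]1CC[C@]2(C)[C@H](CC[C@](C)(O)[C@H]2COc2ccc3ccc(=O)oc3c2)C1(C)C | intermediate
18 | angelic acid | C/C=C(/C)C(=O)O | starting material
19 | angelic 2,4,6-trichlorobenzoic anhydride | C/C=C(/C)C(=O)OC(=O)c1c(Cl)cc(Cl)cc1Cl | intermediate
20 | CNP0189964.2, (3R,5S,8S,9R,10R)-8-hydroxy-11-[(2-oxo-2H-chromen-7-yl)oxy]driman-3-yl (Z)-2-methylbut-2-enoate | C/C=C(/C)C(=O)O[C@@H]1CC[C@]2(C)[C@H](CC[C@](C)(O)[C@H]2COc2ccc3ccc(=O)oc3c2)C1(C)C | target

Total step count: 11. Longest linear sequence: 11 steps, from 1 to 20.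

Steps most likely to fail

Step 4.
- **What may go wrong:** The cyclised alkoxy radical may fragment back to the open C4 radical faster than it is reduced, so the isopropenyl group is merely hydrogenated. The two faces of the aldehyde may also be poorly differentiated.
- **Fallback:** It sets out from 7 and comes back at 8. It keeps the C3–C4 closure but changes the acceptor from C=O to C≡N and sets C3 by hydride instead of in the radical event.
- **Nitrile:** I2 and aqueous NH3 in THF should convert the aldehyde into 3-[(1R,6R)-1,3-dimethyl-2-oxo-6-(prop-1-en-2-yl)cyclohex-3-en-1-yl]propanenitrile F1.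
- **Cyclisation:** The known iron-hydride alkene–nitrile cyclisation (Fe(acac)3, PhSiH3, EtOH, 60 °C) closes ring A 6-exo-dig. It passes through an iminyl radical that does not readily reopen and should give 3-imino-11-nordrim-7-en-9-one F2.
- **Hydrolysis:** Aqueous acidic work-up hydrolyses F2 to (5R,10R)-11-nordrim-7-ene-3,9-dione F3.
- **Reduction:** NaBH4 in MeOH/CH2Cl2 at −78 °C should reduce the saturated C3 ketone in preference to the hindered conjugated C9 ketone. Axial hydride delivery then gives the equatorial 3R alcohol 8.

Step 8.
- **What may go wrong:** Hydrogen-atom transfer to the hindered trisubstituted alkene may be slow, or the capture of the C8 radical by O2 may show poor facial selectivity.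
- **Fallback:** It sets out from 12 and comes back at 14. It replaces radical oxygenation by a concerted oxygen transfer followed by ionic opening.
- **Epoxidation:** mCPBA with NaHCO3 in CH2Cl2 at 0 °C should deliver oxygen to the face opposite the C10 methyl. This gives (3R,5S,7S,8R,9R,10R)-3-(tert-butyldimethylsilyloxy)-7,8-epoxydriman-11-ol F4, which fixes the C8–O configuration.
- **Opening:** LiEt3BH in THF at reflux should open the epoxide by SN2 attack at the secondary C7. Attack at C8 is blocked by its full substitution and by the C10 methyl.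

Step 9.
- **What may go wrong:** Displacement at C11 may be sluggish, because this primary carbon is flanked by two fully substituted ring carbons. The activated alcohol could then be lost through elimination or fragmentation while the betaine is consumed.
- **Fallback:** It sets out from 14 and comes back at 16. It forms the other C–O bond of the ether, so the hindered alcohol acts as nucleophile rather than as electrophile.
- **Coupling:** A Buchwald–Hartwig-type C–O coupling of 14 with commercial 7-bromocoumarin is used (Pd2(dba)3, tBuBrettPhos, Cs2CO3, toluene, 90 °C). The tertiary C8 hydroxyl does not take part. This fallback makes no compound outside the list (F0).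

Further compounds
F1 | step 4 | 3-[(1R,6R)-1,3-dimethyl-2-oxo-6-(prop-1-en-2-yl)cyclohex-3-en-1-yl]propanenitrile | N#CCC[C@]1(C)[C@H](CC=C(C)C1=O)C(C)=C
F2 | step 4 | (5R,10R)-3-imino-11-nordrim-7-en-9-one | N=C1CC[C@]2(C)[C@H](CC=C(C)C2=O)C1(C)C
F3 | step 4 | (5R,10R)-11-nordrim-7-ene-3,9-dione | O=C1CC[C@]2(C)[C@H](CC=C(C)C2=O)C1(C)C
F4 | step 8 | (3R,5S,7S,8R,9R,10R)-3-(tert-butyldimethylsilyloxy)-7,8-epoxydriman-11-ol | CC(C)(C)[Si](C)(C)O[C@@H]1CC[C@]2(C)[C@H](C[C@@H]3O[C@]3(C)[C@H]2CO)C1(C)C
F0 | step 9 | none | none
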